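**Assumption:** 4,6-dibromoresorcinol, 4-bromoresorcinol, prenylboronic acid pinacol ester and the (2S,5S)-imidazolidinone catalyst are taken as commercial. The target is (3R), as read from the given SMILES.

## Retrosynthetic overview

- Both 1,1-dimethylallyl groups are installed last-but-one, in one operation, from a 6,5'-dibromo-isoflavan by a twofold γ-selective prenyl Suzuki coupling; MOM removal ends the route.
- The only ring that is built is the dihydropyran, closed (O1–C2) by Mitsunobu etherification of a 2-aryl-3-(2-hydroxyaryl)propan-1-ol. Both benzene rings are bought.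
- Key disconnection C3–C1': the α-carbon of a 3-arylpropanal is made electrophilic (enamine radical cation, a chiral catalytic enolonium equivalent) and is attacked by the nucleophilic C–H of a resorcinol bis-MOM ether. This sets C3 (R) directly.
- The aldehyde comes from 4,6-dibromoresorcinol diacetate by a mono-Heck reaction with allyl alcohol; the arene comes from 4-bromoresorcinol. Acetates on ring A and MOM ethers on ring B differentiate the two resorcinols for the ring closure.

## Route

**Step 1**
Reactants: 1 4,6-dibromoresorcinol; 2 acetic anhydride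
Product: 3 4,6-dibromo-1,3-phenylene diacetate
Conditions: Ac2O, pyridine, DMAP (cat.), CH2Cl2, 0 °C → rt
Reagents that add atoms: acetic anhydride, CC(=O)OC(C)=O
Why: Plain O-acetylation (esterification) of both phenols; the acetates shield ring A from the oxidant in step 4 and can later be removed by methanolysis without touching MOM ethers.

**Step 2**
Reactants: 3 4,6-dibromo-1,3-phenylene diacetate (3 equiv, excess recovered); 4 allyl alcohol
Product: 5 4-bromo-6-(3-oxopropyl)-1,3-phenylene diacetate
Conditions: Pd(OAc)2 (5 mol%), Bu4NCl, NaHCO3, DMF, 70 °C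
Reagents that add atoms: allyl alcohol, C=CCO
Why: Jeffery-type Heck reaction of allyl alcohol, in which aryl-Pd adds to the terminal carbon and β-hydride elimination towards the carbinol gives the enol and hence the 3-arylpropanal; the two C–Br bonds are equivalent, so excess 3 and the slower second oxidative addition on the more electron-rich product hold the reaction at mono-coupling.

**Step 3**
Reactants: 6 4-bromoresorcinol; 7 chloromethyl methyl ether
Product: 8 1-bromo-2,4-bis(methoxymethoxy)benzene
Conditions: NaH, DMF, 0 °C; MOMCl, 0 °C → rt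
Reagents that add atoms: chloromethyl methyl ether, COCCl
Why: Williamson-type O-alkylation (MOM protection) of both phenoxides; MOM ethers keep the ring electron-rich and survive CAN, borohydride, carbonate and Pd.

**Step 4**
Reactants: 5 4-bromo-6-(3-oxopropyl)-1,3-phenylene diacetate; 8 1-bromo-2,4-bis(methoxymethoxy)benzene (4 equiv, excess recovered)
Product: 11 4-bromo-6-[(2R)-2-[5-bromo-2,4-bis(methoxymethoxy)phenyl]-3-hydroxypropyl]benzene-1,3-diol, via α-aryl aldehyde 9 (not isolated), via diacetate alcohol 10 (not isolated)
Conditions: (2S,5S)-5-benzyl-2-tert-butyl-3-methylimidazolidin-4-one·TFA (20 mol%), CAN (2.5 equiv), NaHCO3, H2O (2 equiv), DME, −30 °C; then NaBH4, MeOH, −30 → 0 °C; then K2CO3 (0.3 equiv), MeOH, rt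
Reagents that add atoms: none
Why: Proposed new method: the imidazolidinone enamine of 5 is oxidised by CAN to a 3π-electron radical cation (organo-SOMO activation, a chiral enolonium equivalent) whose α-carbon is attacked by C5–H of 8 (para to one OMOM, ortho to the other, the most nucleophilic and least hindered site) on the face anti to the catalyst's benzyl group, which by the standard model gives (R)-9 (if the sense proved opposite, the (2R,5R) catalyst would be used); a second electron transfer and loss of H+ rearomatise the ring, NaBH4 fixes the α-aryl aldehyde as the configurationally stable alcohol 10 before it can enolise and carbonate methanolysis removes the two acetates; the closest known reactions are the intramolecular organo-SOMO α-arylation of aldehydes with anisole rings and the intermolecular SOMO α-allylation and α-heteroarylation.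

**Step 5**
Reactants: 11 4-bromo-6-[(2R)-2-[5-bromo-2,4-bis(methoxymethoxy)phenyl]-3-hydroxypropyl]benzene-1,3-diol
Product: 12 (3R)-6-bromo-3-[5-bromo-2,4-bis(methoxymethoxy)phenyl]-3,4-dihydro-2H-chromen-7-ol
Conditions: PPh3, DIAD, THF (0.01 M), 0 °C → rt
Reagents that add atoms: none
Why: Intramolecular Mitsunobu etherification in which only the ortho phenol of ring A can reach the primary carbinol (6-membered ring), while the B-ring oxygens are MOM-blocked so the competing dihydrobenzofuran cannot form; the stereocentre is next to, not at, the reacting carbon and is untouched.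

**Step 6**
Reactants: 12 (3R)-6-bromo-3-[5-bromo-2,4-bis(methoxymethoxy)phenyl]-3,4-dihydro-2H-chromen-7-ol; 13 prenylboronic acid pinacol ester (4 equiv)
Product: 14 (3R)-3-[2,4-bis(methoxymethoxy)-5-(2-methylbut-3-en-2-yl)phenyl]-6-(2-methylbut-3-en-2-yl)-3,4-dihydro-2H-chromen-7-ol
Conditions: Pd(OAc)2 (5 mol%), γ-selective biarylphosphine ligand (regiodivergent allyl–aryl coupling system; the specific ligand is left open because I could not recall it with confidence), K3PO4 (aq.), THF, 40 °C
Reagents that add atoms: prenylboronic acid pinacol ester, CC(C)=CCB1OC(C)(C)C(C)(C)O1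
Why: Twofold γ-selective Suzuki–Miyaura allyl–aryl coupling, in which SE2' transmetalation places Pd on the tertiary allyl carbon and fast reductive elimination gives the branched Ar–C(CH3)2–CH=CH2 group at both C–Br positions; the free phenol, MOM ethers and the remote stereocentre are inert.

**Step 7**
Reactants: 14 (3R)-3-[2,4-bis(methoxymethoxy)-5-(2-methylbut-3-en-2-yl)phenyl]-6-(2-methylbut-3-en-2-yl)-3,4-dihydro-2H-chromen-7-ol
Product: 15 Manuifolin E, 4-[(3R)-7-hydroxy-6-(2-methylbut-3-en-2-yl)-3,4-dihydro-2H-chromen-3-yl]-6-(2-methylbut-3-en-2-yl)benzene-1,3-diol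
Conditions: 2 M HCl, MeOH–THF, rt → 40 °C
Reagents that add atoms: none
Why: Acid-catalysed acetal exchange (MOM cleavage) into methanol; dilute HCl in alcohol leaves o-(1,1-dimethylallyl)phenols intact because protonating the terminal alkene would need an unstabilised secondary cation, and C3 carries no acidic hydrogen.

## Compound list

1 | 4,6-dibromoresorcinol | Oc1cc(O)c(Br)cc1Br | starting material
2 | acetic anhydride | CC(=O)OC(C)=O | starting material
3 | 4,6-dibromo-1,3-phenylene diacetate | CC(=O)Oc1cc(OC(C)=O)c(Br)cc1Br | intermediate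
4 | allyl alcohol | C=CCO | starting material
5 | 4-bromo-6-(3-oxopropyl)-1,3-phenylene diacetate | CC(=O)Oc1cc(OC(C)=O)c(CCC=O)cc1Br | intermediate
6 | 4-bromoresorcinol | Oc1ccc(Br)c(O)c1 | starting material
7 | chloromethyl methyl ether | COCCl | starting material
8 | 1-bromo-2,4-bis(methoxymethoxy)benzene | COCOc1ccc(Br)c(OCOC)c1 | intermediate
9 | (2R)-3-[2,4-bis(acetyloxy)-5-bromophenyl]-2-[5-bromo-2,4-bis(methoxymethoxy)phenyl]propanal | O=C[C@@H](c1cc(Br)c(OCOC)cc1OCOC)Cc1cc(Br)c(OC(C)=O)cc1OC(C)=O | intermediate (not isolated)
10 | 4-bromo-6-[(2R)-2-[5-bromo-2,4-bis(methoxymethoxy)phenyl]-3-hydroxypropyl]-1,3-phenylene diacetate | OC[C@@H](c1cc(Br)c(OCOC)cc1OCOC)Cc1cc(Br)c(OC(C)=O)cc1OC(C)=O | intermediate (not isolated)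
11 | 4-bromo-6-[(2R)-2-[5-bromo-2,4-bis(methoxymethoxy)phenyl]-3-hydroxypropyl]benzene-1,3-diol | OC[C@@H](c1cc(Br)c(OCOC)cc1OCOC)Cc1cc(Br)c(O)cc1O | intermediate
12 | (3R)-6-bromo-3-[5-bromo-2,4-bis(methoxymethoxy)phenyl]-3,4-dihydro-2H-chromen-7-ol | Brc1cc2c(cc1O)OC[C@@H](c1cc(Br)c(OCOC)cc1OCOC)C2 | intermediate
13 | prenylboronic acid pinacol ester, 4,4,5,5-tetramethyl-2-(3-methylbut-2-en-1-yl)-1,3,2-dioxaborolane | CC(C)=CCB1OC(C)(C)C(C)(C)O1 | starting material
14 | (3R)-3-[2,4-bis(methoxymethoxy)-5-(2-methylbut-3-en-2-yl)phenyl]-6-(2-methylbut-3-en-2-yl)-3,4-dihydro-2H-chromen-7-ol | C=CC(C)(C)c1cc2c(cc1O)OC[C@@H](c1cc(C(C)(C)C=C)c(OCOC)cc1OCOC)C2 | intermediate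
15 | Manuifolin E | C=CC(C)(C)c1cc2c(cc1O)OC[C@@H](c1cc(C(C)(C)C=C)c(O)cc1O)C2 | target

## Count and risks

Total steps: 7. Longest linear sequence: 6 (steps 1, 2, 4, 5, 6, 7 from 4,6-dibromoresorcinol); step 3 is a one-step side branch.

The three steps most likely to fail are steps 4, 6 and 7.

**Step 4 (intermolecular radical-cation α-arylation).** The arene 8 may be too weak a partner, so that nitrate trapping of the radical cation wins. The fallback sets out from 8 and returns at 11. It keeps the enamine of 5 but moves the reversed polarity onto the arene: 8 is treated with [hydroxy(tosyloxy)iodo]mesitylene in trifluoroethanol at rt, which iodanates C5 without strong acid and gives [5-bromo-2,4-bis(methoxymethoxy)phenyl](2,4,6-trimethylphenyl)iodonium 4-methylbenzenesulfonate F1. F1 then arylates the same imidazolidinone enamine of 5 under CuBr catalysis (NaHCO3, toluene–Et2O, rt), the non-mesityl aryl being transferred from aryl–Cu(III). In-situ NaBH4 and K2CO3/MeOH as before lead through 9 and 10 to 11.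

**Step 6 (double γ-selective coupling).** Linear prenyl isomers or incomplete coupling at the two ortho-oxygenated bromides are the risk. The fallback sets out from 12 and returns at 14, and it fixes the regiochemistry by construction. 12 is arylated twice with isobutyraldehyde (Pd(OAc)2, rac-BINAP, Cs2CO3, dioxane, 80 °C; Pd-catalysed α-arylation of an α-branched aldehyde can only give Ar–C(CH3)2–CHO). This gives 2-[(3R)-3-[2,4-bis(methoxymethoxy)-5-(2-methyl-1-oxopropan-2-yl)phenyl]-7-hydroxy-3,4-dihydro-2H-chromen-6-yl]-2-methylpropanal F2, whose A-ring aldehyde may rest as the lactol with the 7-OH. Double Wittig methylenation with excess Ph3P=CH2 (THF, 0 °C → rt) then gives 14.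

**Step 7 (acidic MOM removal with two acid-sensitive alkenes present).** Cyclisation of the o-(1,1-dimethylallyl)phenols or alkylation of the resorcinol rings by the released MOM cation is the risk. The fallback sets out from 12 and returns at 15 by changing the order. The MOM ethers are cleaved at the dibromide stage (2 M HCl, MeOH, 40 °C, no alkene yet present) to give 4-bromo-6-[(3R)-6-bromo-7-hydroxy-3,4-dihydro-2H-chromen-3-yl]benzene-1,3-diol F3. The twofold γ-selective prenyl Suzuki coupling of step 6 is then run on this unprotected triphenol (as its phenoxides in aqueous K3PO4/THF) and gives 15 directly, so the alkenes never meet acid.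

## Further compounds

F1 | step 4 | [5-bromo-2,4-bis(methoxymethoxy)phenyl](2,4,6-trimethylphenyl)iodonium 4-methylbenzenesulfonate | COCOc1cc(OCOC)c(cc1Br)[I+]c1c(C)cc(C)cc1C.Cc1ccc(cc1)S(=O)(=O)[O-]
F2 | step 6 | 2-[(3R)-3-[2,4-bis(methoxymethoxy)-5-(2-methyl-1-oxopropan-2-yl)phenyl]-7-hydroxy-3,4-dihydro-2H-chromen-6-yl]-2-methylpropanal | O=CC(C)(C)c1cc2c(cc1O)OC[C@@H](c1cc(C(C)(C)C=O)c(OCOC)cc1OCOC)C2
F3 | step 7 | 4-bromo-6-[(3R)-6-bromo-7-hydroxy-3,4-dihydro-2H-chromen-3-yl]benzene-1,3-diol | Brc1cc2c(cc1O)OC[C@@H](c1cc(Br)c(O)cc1O)C2
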